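The plan rests on cutting both bonds from C11 to ring B (C6–C11 and C7–C11). The target's gem-dimethylcyclopropane C6–C7–C11 sits α,β to the C8 ketone and on the face of ring B opposite the C5 methyl. One isopropylidene transfer from diphenylsulfonium isopropylide to the C6=C7 arm of a cross-conjugated 6,9-dien-8-one therefore closes the three-membered ring, makes two C–C bonds and sets C6 and C7. The precursor is the 1α-aryl-4,5-dimethyl dienone with both phenols as MOM ethers and the acetyl group stored as its TIPS enol ether. C1 is set earlier by trans-diaxial epoxide opening, and the spared C9=C10 enone later takes up the C6' phenol.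

Key step: step 12

Remark on locants: C1 benzylic CH, C4 CHMe, C5 CMe, C6/C7 cyclopropane CH, C8/C9 ketones, C10 O-bearing carbon, C11 CMe2. Ring A is C1–C5 plus C10 and ring B is C5–C10. On the arene, C1' is acyl, C2' OH, C4' OMe, C5' is bonded to C1 and C6' to O. α is the face of the C5 methyl and β the opposite face.
Remark on the target: the configuration planned for is 1R,4R,5R,6S,7R,10S, with the C1 aryl, C4 methyl, C5 methyl and C10 oxygen all α and the cyclopropane β.
Remark on abbreviations: Ar = 6-methoxy-2,4-bis(methoxymethoxy)-3-[1-(triisopropylsilyloxy)ethenyl]phenyl; MOM = CH2OCH3; TIPS = Si(i-Pr)3.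
Remark on C1: in the open enone the aryl group is axial and syn to the C5 methyl, which is the less stable arrangement. It is therefore set kinetically in step 8, and no equilibrating acid or base is used until ring closure in step 14.
Assumption: the (R,S,S)-phosphoramidite is taken to deliver methyl to the enone face that gives 3R, mirroring the S-selectivity of its antipode with cyclohexenone. If the sense is reversed, the ligand antipode is used.

Step 1
Reactants: 1 2-methylcyclohex-2-en-1-one
Product: 2 (3R)-2,3-dimethylcyclohexan-1-one (both C2 epimers)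
Conditions: AlMe3 (1.4 equiv), Cu(O2C-2-thienyl) (2 mol %), phosphoramidite from (R)-BINOL and bis[(S)-1-phenylethyl]amine (4 mol %), Et2O, −30 °C; aq. NH4Cl
Reagents that add atoms: trimethylaluminium, C[Al](C)C
Why: Copper-catalysed asymmetric conjugate addition in which the chiral phosphoramidite–copper complex selects the enone face and so sets C4 (ketone C3) as R, while the C2 centre formed on protonation is irrelevant because it is enolised in step 2.

Step 2
Reactants: 2 (3R)-2,3-dimethylcyclohexan-1-one; 3 but-3-en-2-one (methyl vinyl ketone)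
Product: 5 cis-4,5-dimethyl octalone (4α,5α-dimethyl-9-en-8-one; (4aS,5R)-4a,5-dimethyl-4,4a,5,6,7,8-hexahydronaphthalen-2(3H)-one), via Michael adduct diketone 4 (not isolated)
Conditions: H2SO4 (cat.), toluene, reflux, Dean–Stark
Reagents that add atoms: none
Why: Acid-catalysed Robinson annulation in which the more substituted enol attacks methyl vinyl ketone anti to the neighbouring pseudo-axial C4 methyl, setting quaternary C5 with the two methyl groups cis, and aldol condensation of the diketone then closes ring B.

Step 3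
Reactants: 5 cis-4,5-dimethyl octalone
Product: 6 8-acetoxy-4α,5α-dimethyl-1(10),8-diene (heteroannular dienol acetate)
Conditions: isopropenyl acetate, p-TsOH·H2O (cat.), reflux
Reagents that add atoms: isopropenyl acetate, CC(=C)OC(C)=O
Why: Acid-catalysed enol acetylation under equilibrating conditions gives the thermodynamic heteroannular dienol acetate, the standard way to move an enone double bond out of conjugation, and touches no stereocentre.

Step 4
Reactants: 6 dienol acetate
Product: 8 4α,5α-dimethyl-1(10)-en-8α-ol, via β,γ-enone 7 (not isolated)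
Conditions: NaBH4, EtOH–THF–H2O, 0 °C → rt
Reagents that add atoms: none
Why: Deconjugative borohydride reduction of a dienol acetate, in which deacetylation and kinetic protonation at C9 give the β,γ-enone, which is reduced faster than it reconjugates, with axial hydride delivery giving mainly the equatorial 8α-alcohol (a centre erased in step 9).

Step 5
Reactants: 8 4α,5α-dimethyl-1(10)-en-8α-ol
Product: 9 1β,10β-epoxy-4α,5α-dimethyldecalin-8α-ol
Conditions: m-CPBA, NaHCO3, CH2Cl2, 0 °C
Reagents that add atoms: 3-chloroperoxybenzoic acid, OOC(=O)c1cccc(Cl)c1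
Why: Prilezhaev epoxidation in which the peracid reaches the trisubstituted C1=C10 alkene from the β face, away from the axial C5 methyl as with Δ5-steroids, and the minor α-epoxide is removed by chromatography.

Step 6
Reactants: 10 2',6'-dihydroxy-4'-methoxyacetophenone
Product: 11 4'-methoxy-2',6'-bis(methoxymethoxy)acetophenone
Conditions: NaH, MOMCl, DMF, 0 °C → rt
Reagents that add atoms: chloromethyl methyl ether, COCCl
Why: Williamson-type ether formation, with NaH used to break the hydrogen bonds of both phenols to the ketone.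

Step 7
Reactants: 11 bis-MOM acetophenone
Product: 13 1-[4-methoxy-2,6-bis(methoxymethoxy)phenyl]-1-(triisopropylsilyloxy)ethene, via potassium enolate 12 (not isolated)
Conditions: KN(SiMe3)2, THF, −78 °C; i-Pr3SiOTf, −78 → 0 °C
Reagents that add atoms: triisopropylsilyl triflate, CC(C)[Si](OS(=O)(=O)C(F)(F)F)(C(C)C)C(C)C
Why: O-silylation of the enolate stores the acetyl group without having to ketalise a carbonyl flanked by two ortho substituents, removes its acidic protons for steps 8, 11 and 12, and provides the nucleophile of step 13.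

Step 8
Reactants: 13 aryl silyl enol ether; 9 epoxy alcohol
Product: 17 1α-Ar-4α,5α-dimethyldecalin-8α,10β-diol, via aryllithium 14 (not isolated), via arylmagnesium bromide 15 (not isolated), via bromomagnesium alkoxide 16 (not isolated)
Conditions: 13 (2.5 equiv), n-BuLi, THF, 0 °C; MgBr2·OEt2; copper iodide CuI (15 mol %); add 16 [from 9 and MeMgBr (1.0 equiv), THF, 0 °C]; 0 → 45 °C; aq. NH4Cl
Reagents that add atoms: none
Why: Directed ortho-lithiation between OMOM and OMe is followed by copper-catalysed Grignard opening of the epoxide under Fürst–Plattner (trans-diaxial) control, so the aryl group attacks the secondary C1 anti to the C–O bond from the α face and sets the axial 1α-aryl/10β-ol pair, the course known for 6β-alkylation of steroidal 5α,6α-epoxides.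

Step 9
Reactants: 17 diol
Product: 18 1α-Ar-10β-hydroxy-4α,5α-dimethyldecalin-8-one
Conditions: (n-Pr)4N[RuO4] (5 mol %), N-methylmorpholine N-oxide, 4 Å MS, CH2Cl2, rt
Reagents that add atoms: none
Why: Ley–Griffith oxidation, in which only the secondary C8 alcohol can be oxidised and the neutral medium spares the MOM ethers, the enol ether and the tertiary alcohol.

Step 10
Reactants: 18 β-hydroxy ketone
Product: 19 1α-Ar-4α,5α-dimethyl-9-en-8-one
Conditions: NaOH (0.1 M), MeOH–THF, 0 °C → rt, quenched at full conversion
Reagents that add atoms: none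
Why: E1cB dehydration of a β-hydroxy ketone in which only C9–H is acidic and the axial 10β-hydroxide leaves, brief contact with dilute alkali being the method that keeps axial 6β-substituents in place in 5α-hydroxy-3-keto steroids.

Step 11
Reactants: 19 1α-aryl enone
Product: 21 1α-Ar-4α,5α-dimethyl-6,9-dien-8-one (precursor of the key step), via lithium dienolate 20 (not isolated)
Conditions: LiN(i-Pr)2, THF, −78 °C; PhS(Cl)=N-t-Bu, −78 °C
Reagents that add atoms: none
Why: Mukaiyama dehydrogenation in which kinetic deprotonation of the enone occurs at the α' carbon C7, the enolate is sulfenylated there and the adduct undergoes syn elimination at −78 °C, so the vinylogous C1–H is not touched.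

Step 12
Reactants: 21 1α-aryl dienone; 22 isopropyldiphenylsulfonium tetrafluoroborate
Product: 24 1α-Ar-aristol-9-en-8-one (6β,7β-isopropylidene), via sulfonium ylide 23 (not isolated)
Conditions: 22 (1.6 equiv), t-BuLi (1.5 equiv), DME–THF, −78 °C; then 21, −78 → −40 °C; pH 7 buffer
Reagents that add atoms: none
Why: Corey–Chaykovsky-type isopropylidene transfer (Michael-initiated ring closure): the ylide carbon C11 adds 1,4 to C6 and the C7 enolate then displaces Ph2S from C11 in a 3-exo-tet closure, so C6–C11 and C7–C11 form in one operation. The closest known reactions are gem-dimethylcyclopropanation of cyclic enones with this ylide and sulfur-ylide cyclopropanation of steroidal 1,4-dien-3-ones at the disubstituted alkene. C6 is set by approach to the flat ring B from the β face, because the α face carries the axial C5 methyl next to C6 as well as the axial C1 aryl group, and C7 follows because a three-membered ring can only be cis-fused. Chemoselectivity for C6=C7 over C9=C10 rests on C10 being fully substituted and flanked by C1 and C5. The ylide could remove the vinylogous C1–H, but with the aryl group axial this hydrogen is equatorial and lies near the nodal plane of the dienone π system, the enol ether offers no acidic CH3, and the base is kept in deficit to the salt at −78 °C.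

Step 13
Reactants: 24 protected 1-aryl-aristol-9-en-8-one; 25 4-methoxybenzaldehyde dimethyl acetal
Product: 26 β-methoxy ketone: 24 with the enol ether replaced by C(=O)CH2CH(OMe)(4-MeOC6H4) (both epimers at the methoxy carbon)
Conditions: Me3SiOTf (0.15 equiv), 2,6-di-tert-butyl-4-methylpyridine (0.2 equiv), CH2Cl2, −78 °C
Reagents that add atoms: none
Why: Mukaiyama aldol-type addition of the silyl enol ether to the oxocarbenium ion of the acetal builds the three-carbon bridge of the chalcone without any base while C1–H is still vinylogously acidic, and the new methoxy-bearing centre is lost in step 14.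

Step 14
Reactants: 26 β-methoxy ketone
Product: 28 9-deoxo target 2'-acetate (dihydrobenzofuran closed; C8 ketone; E-chalcone), via free phenol chalcone 27 (not isolated)
Conditions: p-TsOH·H2O (0.3 equiv), MeOH–CH2Cl2, 35 °C; evaporate; Ac2O, pyridine, 0 °C → rt
Reagents that add atoms: acetic anhydride, CC(=O)OC(C)=O
Why: Acid methanolysis removes both MOM acetals (labilised by the flanking aryl ketone) and expels methanol through the p-anisyl-stabilised cation to give the E-enone, the freed C6' phenol, held under C10 by the axial 1α-aryl bond, closes the dihydrofuran by 5-exo-trig oxa-Michael addition from the α face and so sets C10 (O cis to the C5 methyl), and acetylation caps the C2' phenol so that it cannot cyclise onto the chalcone in step 15.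

Step 15
Reactants: 28 ketone acetate
Product: 29 target 2'-acetate (8,9-dione)
Conditions: SeO2, 1,4-dioxane, 90 °C
Reagents that add atoms: selenium dioxide, O=[Se]=O
Why: Riley oxidation of a ketone to a 1,2-diketone, with C9H2 the only enolisable ketone position left (C7 is a cyclopropane CH, the chalcone has none and the ester methyl is inert to SeO2), and once C9 is a carbonyl the C10–O bond can no longer be lost by retro-Michael cleavage.

Step 16
Reactants: 29 diketone acetate
Product: 30 target CNP0121765.1
Conditions: K2CO3 (0.5 equiv), MeOH, 0 °C; AcOH quench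
Reagents that add atoms: none
Why: Base-catalysed methanolysis (transesterification) of the aryl acetate is fast at 0 °C because the hydrogen-bonded phenoxide leaves easily, so the non-enolisable diketone, the cyclopropane and the chalcone never meet strong base and no stereocentre is affected.

Compound list
1 | 2-methylcyclohex-2-en-1-one | CC1=CCCCC1=O | starting material
2 | (3R)-2,3-dimethylcyclohexan-1-one (C2 epimers) | CC1C(=O)CCC[C@H]1C | intermediate
3 | but-3-en-2-one | C=CC(C)=O | starting material
4 | (2S,3R)-2,3-dimethyl-2-(3-oxobutyl)cyclohexan-1-one | CC(=O)CC[C@@]1(C)[C@H](C)CCCC1=O | intermediate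
5 | (4aS,5R)-4a,5-dimethyl-4,4a,5,6,7,8-hexahydronaphthalen-2(3H)-one | C1CC[C@@H](C)[C@]2(C)CCC(=O)C=C12 | intermediate
6 | 8-acetoxy-4α,5α-dimethyl-1(10),8-diene | CC(=O)OC1=CC2=CCC[C@@H](C)[C@]2(C)CC1 | intermediate
7 | 4α,5α-dimethyl-1(10)-en-8-one | O=C1CC2=CCC[C@@H](C)[C@]2(C)CC1 | intermediate
8 | 4α,5α-dimethyl-1(10)-en-8α-ol | O[C@H]1CC2=CCC[C@@H](C)[C@]2(C)CC1 | intermediate
9 | 1β,10β-epoxy-4α,5α-dimethyldecalin-8α-ol | O[C@H]1C[C@@]23O[C@@H]2CC[C@@H](C)[C@]3(C)CC1 | intermediate
10 | 2',6'-dihydroxy-4'-methoxyacetophenone | CC(=O)c1c(O)cc(OC)cc1O | starting material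
11 | 4'-methoxy-2',6'-bis(methoxymethoxy)acetophenone | CC(=O)c1c(OCOC)cc(OC)cc1OCOC | intermediate
12 | potassium enolate of 11 | C=C([O-])c1c(OCOC)cc(OC)cc1OCOC.[K+] | intermediate
13 | TIPS enol ether of 11 | C=C(O[Si](C(C)C)(C(C)C)C(C)C)c1c(OCOC)cc(OC)cc1OCOC | intermediate
14 | Ar–Li | [Li]c1c(OC)cc(OCOC)c(C(=C)O[Si](C(C)C)(C(C)C)C(C)C)c1OCOC | intermediate
15 | Ar–MgBr | Br[Mg]c1c(OC)cc(OCOC)c(C(=C)O[Si](C(C)C)(C(C)C)C(C)C)c1OCOC | intermediate
16 | bromomagnesium 8α-alkoxide of 9 | Br[Mg]O[C@H]1C[C@@]23O[C@@H]2CC[C@@H](C)[C@]3(C)CC1 | intermediate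
17 | 1α-Ar-4α,5α-dimethyldecalin-8α,10β-diol | C=C(O[Si](C(C)C)(C(C)C)C(C)C)c1c(OCOC)cc(OC)c(c1OCOC)[C@H]1CC[C@@H](C)[C@]2(C)CC[C@@H](O)C[C@@]12O | intermediate
18 | 1α-Ar-10β-hydroxy-4α,5α-dimethyldecalin-8-one | C=C(O[Si](C(C)C)(C(C)C)C(C)C)c1c(OCOC)cc(OC)c(c1OCOC)[C@H]1CC[C@@H](C)[C@]2(C)CCC(=O)C[C@@]12O | intermediate
19 | 1α-Ar-4α,5α-dimethyl-9-en-8-one | C=C(O[Si](C(C)C)(C(C)C)C(C)C)c1c(OCOC)cc(OC)c(c1OCOC)[C@H]1CC[C@@H](C)[C@]2(C)CCC(=O)C=C12 | intermediate
20 | lithium 7,9-dien-8-olate of 19 | C=C(O[Si](C(C)C)(C(C)C)C(C)C)c1c(OCOC)cc(OC)c(c1OCOC)[C@H]1CC[C@@H](C)[C@]2(C)CC=C(O[Li])C=C12 | intermediate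
21 | 1α-Ar-4α,5α-dimethyl-6,9-dien-8-one | C=C(O[Si](C(C)C)(C(C)C)C(C)C)c1c(OCOC)cc(OC)c(c1OCOC)[C@H]1CC[C@@H](C)[C@]2(C)C=CC(=O)C=C12 | intermediate
22 | isopropyldiphenylsulfonium tetrafluoroborate | CC(C)[S+](c1ccccc1)c1ccccc1.F[B-](F)(F)F | starting material
23 | diphenylsulfonium isopropylide | C[C-](C)[S+](c1ccccc1)c1ccccc1 | intermediate
24 | 1α-Ar-aristol-9-en-8-one | C=C(O[Si](C(C)C)(C(C)C)C(C)C)c1c(OCOC)cc(OC)c(c1OCOC)[C@H]1CC[C@@H](C)[C@]2(C)[C@H]3[C@H](C3(C)C)C(=O)C=C12 | intermediate
25 | 4-methoxybenzaldehyde dimethyl acetal | COc1ccc(cc1)C(OC)OC | starting material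
26 | β-methoxy ketone (bis-MOM, aristol-9-en-8-one) | COc1ccc(cc1)C(OC)CC(=O)c1c(OCOC)cc(OC)c(c1OCOC)[C@H]1CC[C@@H](C)[C@]2(C)[C@H]3[C@H](C3(C)C)C(=O)C=C12 | intermediate
27 | 9-deoxo target (free C2' phenol) | COc1ccc(/C=C/C(=O)c2c(O)cc(OC)c3c2O[C@]24CC(=O)[C@@H]5[C@@H](C5(C)C)[C@@]2(C)[C@H](C)CC[C@H]34)cc1 | intermediate
28 | 9-deoxo target 2'-acetate | COc1ccc(/C=C/C(=O)c2c(OC(C)=O)cc(OC)c3c2O[C@]24CC(=O)[C@@H]5[C@@H](C5(C)C)[C@@]2(C)[C@H](C)CC[C@H]34)cc1 | intermediate
29 | target 2'-acetate | COc1ccc(/C=C/C(=O)c2c(OC(C)=O)cc(OC)c3c2O[C@]24C(=O)C(=O)[C@@H]5[C@@H](C5(C)C)[C@@]2(C)[C@H](C)CC[C@H]34)cc1 | intermediate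
30 | CNP0121765.1 | COc1ccc(/C=C/C(=O)c2c(O)cc(OC)c3c2O[C@]24C(=O)C(=O)[C@@H]5[C@@H](C5(C)C)[C@@]2(C)[C@H](C)CC[C@H]34)cc1 | target

Total step count: 16. Longest linear sequence: 14 (steps 1–5 and 8–16).

Steps most likely to fail

1. Step 12.
   - What may go wrong: proton transfer from C1 to the ylide would consume ylide and erode the C1 configuration. β-Face approach may be slowed by C4 and its methyl so that facial discrimination drops. 1,2-Addition at C8 is also possible.
   - Fallback: it sets out from 21 and uses a neutral dipole instead of a basic ylide. 2-Diazopropane F1 (from acetone hydrazone and Ag2O, Et2O, −20 °C) should add across C6=C7 from the β face, carbon to C6 and nitrogen to C7, to give the 1-pyrazoline F2. Irradiation through Pyrex at −20 °C extrudes nitrogen and closes the same cyclopropane. The route is rejoined at 24.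

2. Step 8.
   - What may go wrong: opening may be too slow, because a nucleophile with two ortho substituents must reach C1 syn-axial to the C5 methyl. Bromohydrin formation or Lewis-acid rearrangement of the epoxide could then take over.
   - Fallback: it sets out from 5 and sets C1 by hydrogen delivery to the open β face instead of C–C bond formation on the hindered α face.
   - Chloranil in refluxing t-BuOH gives the linear 4α,5α-dimethyl-1,9-dien-8-one F3.
   - Br2 adds to the distal C1=C2 bond to give the 1,2-dibromide F4, and Et3N removes HBr through the vinylogous C1–H to give the 1-bromo-1,9-dien-8-one F5.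
   - Aryllithium 14 and ZnCl2 give the arylzinc chloride F6, and Negishi coupling (Pd(OAc)2, SPhos, THF, 50 °C) gives the 1-aryl-1,9-dien-8-one F7.
   - Hydrogenation of C1=C2 (H2, Pd/C, EtOAc with a little pyridine) from the β face leaves the aryl group α, the enol ether being shielded by its two ortho groups and the TIPS group. The route is rejoined at 19.

3. Step 15.
   - What may go wrong: acid-promoted reopening of the dihydrofuran by retro-oxa-Michael reaction at 90 °C would be followed by loss of the C1 configuration. Loss of the acetate would allow oxidative cyclisation of the chalcone. The cyclopropane could also open.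
   - Fallback: it sets out from 28 and works near or below room temperature. Me3SiOTf/Et3N (CH2Cl2, 0 °C) gives the C8=C9 trimethylsilyl enol ether F8. Rubottom oxidation with dimethyldioxirane (acetone, −40 °C) gives the 9-hydroxy-8-ketone F9, and Dess–Martin periodinane oxidises the acyloin. The route is rejoined at 29.

Further compounds
F1 | step 12 | 2-diazopropane | CC(C)=[N+]=[N-]
F2 | step 12 | 6β,7β-fused 1-pyrazoline of 21 (CMe2 on C6, N on C7) | C=C(O[Si](C(C)C)(C(C)C)C(C)C)c1c(OCOC)cc(OC)c(c1OCOC)[C@H]1CC[C@@H](C)[C@]2(C)[C@H]3[C@H](N=NC3(C)C)C(=O)C=C12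
F3 | step 8 | 4α,5α-dimethyl-1,9-dien-8-one | C1=CC[C@@H](C)[C@]2(C)CCC(=O)C=C12
F4 | step 8 | 1,2-dibromo-4α,5α-dimethyl-9-en-8-one | BrC1C(Br)C[C@@H](C)[C@]2(C)CCC(=O)C=C12
F5 | step 8 | 1-bromo-4α,5α-dimethyl-1,9-dien-8-one | BrC1=CC[C@@H](C)[C@]2(C)CCC(=O)C=C12
F6 | step 8 | Ar–ZnCl | Cl[Zn]c1c(OC)cc(OCOC)c(C(=C)O[Si](C(C)C)(C(C)C)C(C)C)c1OCOC
F7 | step 8 | 1-Ar-4α,5α-dimethyl-1,9-dien-8-one | C=C(O[Si](C(C)C)(C(C)C)C(C)C)c1c(OCOC)cc(OC)c(c1OCOC)C1=CC[C@@H](C)[C@]2(C)CCC(=O)C=C12
F8 | step 15 | C8=C9 trimethylsilyl enol ether of 28 | COc1ccc(/C=C/C(=O)c2c(OC(C)=O)cc(OC)c3c2O[C@]24C=C(O[Si](C)(C)C)[C@@H]5[C@@H](C5(C)C)[C@@]2(C)[C@H](C)CC[C@H]34)cc1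
F9 | step 15 | 9-hydroxy-8-ketone 2'-acetate (C9 epimers) | COc1ccc(/C=C/C(=O)c2c(OC(C)=O)cc(OC)c3c2O[C@]24C(O)C(=O)[C@@H]5[C@@H](C5(C)C)[C@@]2(C)[C@H](C)CC[C@H]34)cc1
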